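Ring D (12-membered lactone) is cut at the C6–C(=O) and acyl C–O bonds (carbon monoxide taken out, leaving an aryl triflate and the secondary alcohol) and at the alkene bond two carbons out from C5 (cross-metathesis of a C5 allyl group with (R)-oct-7-en-2-ol).
Enabling feature: ketal carbon C9a, shared by pyran ring B and tetrahydrofuran ring C, carries CH3, aryl oxygen O9 and furan oxygen O1. Rings B and C are therefore a 1-methylindane, bonded to arene carbon C8a through carbon, with an oxygen inserted; O9–C8a and O1–C9a are cut together back to a tertiary benzylic hydroperoxide.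
The indane is cut at aryl–C1 (aryllithium acylated by a lactone carbonyl) and at the benzylic CH2–C2 bond (lactone enolate alkylation), giving a 2-allyl-6-bromobenzyl bromide and (S)-4-methylbutyrolactone.
Forward order: arene ring A is fully substituted first (O-allylation, Claisen rearrangement, benzylation), the carbocycle is closed, rings B and C form together by oxygen insertion and ketalisation, and ring D is closed last.
Stereochemistry: C3 comes from the (S)-lactone, C3a from alkylation anti to that methyl group, C9a from the enforced cis fusion of rings B and C, and the lactone carbinol from (R)-propylene oxide, carried through with retention.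

Key step: step 11

Assumption: locants of the tricycle follow 2,3,3a,9a-tetrahydro-4H-furo[2,3-b]chromene (O1, C2, C3, C3a, C4, C4a, C5 to C8, C8a, O9, C9a); lactone 7 is taken as a purchasable compound; 12 to 14 are carried as C1-epimer mixtures because C1 becomes planar in step 11.

Step 1
Reactants: 1 2-bromo-5-hydroxy-4-methoxybenzaldehyde
Product: 2 5-(allyloxy)-2-bromo-4-methoxybenzaldehyde
Conditions: allyl bromide, K2CO3, DMF, rt
Reagents that add atoms: allyl bromide, C=CCBr
Why: Williamson O-alkylation of the phenoxide by the allylic bromide, to which the aldehyde and the aryl bromide are inert.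

Step 2
Reactants: 2 5-(allyloxy)-2-bromo-4-methoxybenzaldehyde
Product: 3 2-allyl-6-bromo-3-hydroxy-4-methoxybenzaldehyde
Conditions: N,N-diethylaniline, 195 °C
Reagents that add atoms: none
Why: Aromatic Claisen rearrangement; the allyl group can only reach the one free ortho carbon (the other carries OMe, the para carbon carries Br), and tautomerisation returns the phenol.

Step 3
Reactants: 3 2-allyl-6-bromo-3-hydroxy-4-methoxybenzaldehyde
Product: 4 2-allyl-3-(benzyloxy)-6-bromo-4-methoxybenzaldehyde
Conditions: BnBr, K2CO3, DMF, rt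
Reagents that add atoms: benzyl bromide, BrCc1ccccc1
Why: Williamson benzylation; the benzyl ether should withstand organolithium, Grignard, peroxide and Lewis-acid steps and leaves in the hydrogenation of step 14.

Step 4
Reactants: 4 2-allyl-3-(benzyloxy)-6-bromo-4-methoxybenzaldehyde
Product: 5 [2-allyl-3-(benzyloxy)-6-bromo-4-methoxyphenyl]methanol
Conditions: NaBH4, MeOH/THF, 0 °C
Reagents that add atoms: none
Why: Hydride reduction of the aldehyde by NaBH4, which leaves the aryl bromide, alkene and ethers untouched.

Step 5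
Reactants: 5 [2-allyl-3-(benzyloxy)-6-bromo-4-methoxyphenyl]methanol
Product: 6 2-allyl-3-(benzyloxy)-6-bromo-4-methoxybenzyl bromide
Conditions: PBr3 (0.4 equiv), Et2O, 0 °C; used crude
Reagents that add atoms: phosphorus tribromide, BrP(Br)Br
Why: Bromination of a benzylic alcohol with PBr3 by substitution of the intermediate phosphite; the para-methoxybenzylic bromide is reactive and is therefore not stored.

Step 6
Reactants: 6 2-allyl-3-(benzyloxy)-6-bromo-4-methoxybenzyl bromide; 7 (S)-4-methyldihydrofuran-2(3H)-one
Product: 9 (3S,4S)-3-{[2-allyl-3-(benzyloxy)-6-bromo-4-methoxyphenyl]methyl}-4-methyldihydrofuran-2(3H)-one, via lithium lactone enolate 8 (not isolated)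
Conditions: LiN(i-Pr)2 (LDA, 1.05 equiv), 7 (1.1 equiv), THF, −78 °C; then 6 (1.0 equiv), DMPU, −78 to −40 °C
Reagents that add atoms: none
Why: SN2 alkylation of a butyrolactone enolate by a benzylic bromide; the electrophile should enter anti to the C4 methyl group and give the trans (3S,4S) lactone, and with no free amide base left the arene is not metalated.

Step 7
Reactants: 9 (3S,4S)-3-{[2-allyl-3-(benzyloxy)-6-bromo-4-methoxyphenyl]methyl}-4-methyldihydrofuran-2(3H)-one
Product: 11 (2S)-4-allyl-5-(benzyloxy)-2-[(2S)-1-hydroxypropan-2-yl]-6-methoxy-2,3-dihydro-1H-inden-1-one, via aryllithium 10 (not isolated)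
Conditions: t-BuLi (2.1 equiv), THF, −78 °C; then AcOH in THF, −78 °C; used without storage
Reagents that add atoms: none
Why: Parham cyclisation; bromine–lithium exchange should outrun attack of t-BuLi on the hindered lactone, the aryllithium acylates the lactone carbonyl (5-exo-trig), and the lithium hemiketalate masks the ketone until the cold acid quench, so C2 is not enolised.

Step 8
Reactants: 11 (2S)-4-allyl-5-(benzyloxy)-2-[(2S)-1-hydroxypropan-2-yl]-6-methoxy-2,3-dihydro-1H-inden-1-one
Product: 12 (1RS,2S)-4-allyl-5-(benzyloxy)-2-[(2S)-1-hydroxypropan-2-yl]-6-methoxy-1-methyl-2,3-dihydro-1H-inden-1-ol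
Conditions: MeMgBr (3 equiv), CeCl3 (anhydrous), THF, −78 to 0 °C
Reagents that add atoms: methylmagnesium bromide, C[Mg]Br
Why: Organocerium 1,2-addition of a methyl nucleophile; the low basicity of the cerium reagent suppresses enolisation of the alpha-branched indanone so C2 keeps its configuration, and either C1 epimer serves.

Step 9
Reactants: 12 (1RS,2S)-4-allyl-5-(benzyloxy)-2-[(2S)-1-hydroxypropan-2-yl]-6-methoxy-1-methyl-2,3-dihydro-1H-inden-1-ol
Product: 13 (1RS,2S)-4-allyl-5-(benzyloxy)-2-[(2S)-1-(tert-butyldimethylsilyloxy)propan-2-yl]-6-methoxy-1-methyl-2,3-dihydro-1H-inden-1-ol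
Conditions: TBSCl (1.1 equiv), imidazole, CH2Cl2, 0 °C
Reagents that add atoms: tert-butyldimethylsilyl chloride, CC(C)(C)[Si](C)(C)Cl
Why: Selective silylation of the primary hydroxyl beside a tertiary one; the silyl ether keeps the side-chain oxygen from capturing the benzylic cation of step 10 and still acts as the nucleophile in step 11.

Step 10
Reactants: 13 (1RS,2S)-4-allyl-5-(benzyloxy)-2-[(2S)-1-(tert-butyldimethylsilyloxy)propan-2-yl]-6-methoxy-1-methyl-2,3-dihydro-1H-inden-1-ol
Product: 14 (1RS,2S)-4-allyl-5-(benzyloxy)-1-hydroperoxy-6-methoxy-1-methyl-2-[(2S)-1-(tert-butyldimethylsilyloxy)propan-2-yl]-2,3-dihydro-1H-indene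
Conditions: 50% aq H2O2 (20 equiv), H2SO4 (5 mol %), THF, 0 °C; NaHCO3 quench
Reagents that add atoms: hydrogen peroxide, OO
Why: Acid-catalysed SN1 perhydrolysis of a tertiary benzylic alcohol; the cation stabilised by the para benzyloxy group forms in dilute acid at 0 °C and should be captured by the large excess of H2O2 faster than it loses the C2 proton, while the hydroperoxide is not expected to rearrange in this water-rich medium and the primary silyl ether should survive the short exposure.

Step 11
Reactants: 14 (1RS,2S)-4-allyl-5-(benzyloxy)-1-hydroperoxy-6-methoxy-1-methyl-2-[(2S)-1-(tert-butyldimethylsilyloxy)propan-2-yl]-2,3-dihydro-1H-indene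
Product: 15 (3S,3aS,9aS)-5-allyl-6-(benzyloxy)-7-methoxy-3,9a-dimethyl-2,3,3a,9a-tetrahydro-4H-furo[2,3-b]chromene
Conditions: BF3·OEt2 (0.3 equiv), CH2Cl2, −40 to 0 °C
Reagents that add atoms: none
Why: BF3 binds the terminal peroxide oxygen and, as the O–O bond breaks, arene carbon C7a of the indane migrates from C1 to the inner oxygen, which expands the five-membered carbocycle to the 2-methylchroman-2-ylium ion (ring B, closed by ring expansion through oxygen insertion). The side-chain silyl ether oxygen then adds to the oxocarbenium carbon (ring C, 5-exo-trig), and the silyl group passes from the silyloxonium ion to the hydroxide split from the peroxide, leaving as tert-butyldimethylsilanol. The closest known reaction type is the Hock (cumene hydroperoxide) rearrangement of tertiary benzylic hydroperoxides, including ring-expanding cases in which a nucleophile intercepts the oxocarbenium ion, joined here to the familiar Lewis-acid ketalisation by a silyl ether. The new stereocenter C9a is set by C3a, because the three-atom tether reaches only the face of the planar cation on its own side, so the B/C junction should be cis (9aS), and both C1 epimers of 14 converge. The step needs aryl migration ahead of migration of C2 or methyl, which the benzyloxy group para to the migrating carbon secures; this is why C6 is still an ether and not yet the carboxyl. Low temperature and substoichiometric acid should keep the cation from losing the C3a proton, so the trans relation between the C3 methyl group and C4 set in step 6 is kept.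

Step 12
Reactants: 16 5-bromopent-1-ene; 17 (R)-propylene oxide
Product: 19 (R)-oct-7-en-2-ol, via Grignard reagent 18 (not isolated)
Conditions: Mg, THF, rt; then CuI (10 mol %), 17, −30 to 0 °C; aq NH4Cl
Reagents that add atoms: none
Why: Grignard formation and CuI-catalysed SN2 opening of the epoxide at its unsubstituted carbon, which does not touch the stereocenter and should give the (R)-alcohol.

Step 13
Reactants: 15 (3S,3aS,9aS)-5-allyl-6-(benzyloxy)-7-methoxy-3,9a-dimethyl-2,3,3a,9a-tetrahydro-4H-furo[2,3-b]chromene; 19 (R)-oct-7-en-2-ol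
Product: 20 (2R,7E)-9-[(3S,3aS,9aS)-6-(benzyloxy)-7-methoxy-3,9a-dimethyl-2,3,3a,9a-tetrahydro-4H-furo[2,3-b]chromen-5-yl]non-7-en-2-ol (E drawn; either alkene isomer serves)
Conditions: second-generation Grubbs catalyst (5 mol %), 19 (3 equiv), 1,4-benzoquinone (10 mol %), CH2Cl2, 40 °C
Reagents that add atoms: none
Why: Olefin cross-metathesis of two terminal alkenes, driven by loss of ethene and by the excess of the alkenol; benzoquinone should suppress migration of the allyl double bond, and the alkene geometry is erased in step 14.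

Step 14
Reactants: 20 (2R,7E)-9-[(3S,3aS,9aS)-6-(benzyloxy)-7-methoxy-3,9a-dimethyl-2,3,3a,9a-tetrahydro-4H-furo[2,3-b]chromen-5-yl]non-7-en-2-ol
Product: 21 (3S,3aS,9aS)-5-[(8R)-8-hydroxynonyl]-7-methoxy-3,9a-dimethyl-2,3,3a,9a-tetrahydro-4H-furo[2,3-b]chromen-6-ol
Conditions: H2 (1 atm), Pd/C, EtOAc, rt
Reagents that add atoms: none
Why: Heterogeneous hydrogenation saturates the alkene and hydrogenolyses the benzyl ether in one operation, while the ketal and the carbinol are inert in neutral ethyl acetate.

Step 15
Reactants: 21 (3S,3aS,9aS)-5-[(8R)-8-hydroxynonyl]-7-methoxy-3,9a-dimethyl-2,3,3a,9a-tetrahydro-4H-furo[2,3-b]chromen-6-ol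
Product: 22 (3S,3aS,9aS)-5-[(8R)-8-hydroxynonyl]-7-methoxy-3,9a-dimethyl-2,3,3a,9a-tetrahydro-4H-furo[2,3-b]chromen-6-yl trifluoromethanesulfonate
Conditions: PhNTf2, K2CO3, DMF, rt
Reagents that add atoms: N-phenylbis(trifluoromethanesulfonimide), O=S(=O)(N(c1ccccc1)S(=O)(=O)C(F)(F)F)C(F)(F)F
Why: Chemoselective O-triflation of a phenoxide by PhNTf2; the secondary alcohol is not deprotonated by K2CO3 and should not react with this mild triflating agent.

Step 16
Reactants: 22 (3S,3aS,9aS)-5-[(8R)-8-hydroxynonyl]-7-methoxy-3,9a-dimethyl-2,3,3a,9a-tetrahydro-4H-furo[2,3-b]chromen-6-yl trifluoromethanesulfonate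
Product: 23 lasiodiplactone A
Conditions: Pd(OAc)2 (10 mol %), dppp (12 mol %), CO (1 atm), K2CO3, toluene/DMF, 90 °C, slow addition to high dilution
Reagents that add atoms: carbon monoxide, [C-]#[O+]
Why: Palladium-catalysed carbonylative macrolactonisation (intramolecular alkoxycarbonylation): the triflate adds oxidatively to zerovalent palladium formed in the flask, CO inserts, and the side-chain hydroxyl opens the aroyl-palladium species to close ring D, without breaking the carbinol C–O bond, so the (R) centre is retained.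

Compound list
1 | 2-bromo-5-hydroxy-4-methoxybenzaldehyde | COc1cc(Br)c(C=O)cc1O | starting material
2 | 5-(allyloxy)-2-bromo-4-methoxybenzaldehyde | COc1cc(Br)c(C=O)cc1OCC=C | intermediate
3 | 2-allyl-6-bromo-3-hydroxy-4-methoxybenzaldehyde | COc1cc(Br)c(C=O)c(CC=C)c1O | intermediate
4 | 2-allyl-3-(benzyloxy)-6-bromo-4-methoxybenzaldehyde | COc1cc(Br)c(C=O)c(CC=C)c1OCc1ccccc1 | intermediate
5 | [2-allyl-3-(benzyloxy)-6-bromo-4-methoxyphenyl]methanol | COc1cc(Br)c(CO)c(CC=C)c1OCc1ccccc1 | intermediate
6 | 2-allyl-3-(benzyloxy)-6-bromo-4-methoxybenzyl bromide | COc1cc(Br)c(CBr)c(CC=C)c1OCc1ccccc1 | intermediate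
7 | (S)-4-methyldihydrofuran-2(3H)-one | O=C1C[C@H](C)CO1 | starting material
8 | lithium enolate of 7 (not isolated) | [Li]OC1=C[C@H](C)CO1 | intermediate
9 | (3S,4S)-3-{[2-allyl-3-(benzyloxy)-6-bromo-4-methoxyphenyl]methyl}-4-methyldihydrofuran-2(3H)-one | COc1cc(Br)c(C[C@H]2[C@H](C)COC2=O)c(CC=C)c1OCc1ccccc1 | intermediate
10 | aryllithium from 9, lithium in place of bromine (not isolated) | COc1cc([Li])c(C[C@H]2[C@H](C)COC2=O)c(CC=C)c1OCc1ccccc1 | intermediate
11 | (2S)-4-allyl-5-(benzyloxy)-2-[(2S)-1-hydroxypropan-2-yl]-6-methoxy-2,3-dihydro-1H-inden-1-one | COc1cc2c(c(CC=C)c1OCc1ccccc1)C[C@@H]([C@H](C)CO)C2=O | intermediate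
12 | (1RS,2S)-4-allyl-5-(benzyloxy)-2-[(2S)-1-hydroxypropan-2-yl]-6-methoxy-1-methyl-2,3-dihydro-1H-inden-1-ol | COc1cc2c(c(CC=C)c1OCc1ccccc1)C[C@@H]([C@H](C)CO)C2(C)O | intermediate
13 | (1RS,2S)-4-allyl-5-(benzyloxy)-2-[(2S)-1-(tert-butyldimethylsilyloxy)propan-2-yl]-6-methoxy-1-methyl-2,3-dihydro-1H-inden-1-ol | COc1cc2c(c(CC=C)c1OCc1ccccc1)C[C@@H]([C@H](C)CO[Si](C)(C)C(C)(C)C)C2(C)O | intermediate
14 | (1RS,2S)-4-allyl-5-(benzyloxy)-1-hydroperoxy-6-methoxy-1-methyl-2-[(2S)-1-(tert-butyldimethylsilyloxy)propan-2-yl]-2,3-dihydro-1H-indene | COc1cc2c(c(CC=C)c1OCc1ccccc1)C[C@@H]([C@H](C)CO[Si](C)(C)C(C)(C)C)C2(C)OO | intermediate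
15 | (3S,3aS,9aS)-5-allyl-6-(benzyloxy)-7-methoxy-3,9a-dimethyl-2,3,3a,9a-tetrahydro-4H-furo[2,3-b]chromene | COc1cc2c(c(CC=C)c1OCc1ccccc1)C[C@H]1[C@H](C)CO[C@@]1(C)O2 | intermediate
16 | 5-bromopent-1-ene | C=CCCCBr | starting material
17 | (R)-propylene oxide | C[C@@H]1CO1 | starting material
18 | pent-4-en-1-ylmagnesium bromide (not isolated) | C=CCCC[Mg]Br | intermediate
19 | (R)-oct-7-en-2-ol | C[C@@H](O)CCCCC=C | intermediate
20 | (2R,7E)-9-[(3S,3aS,9aS)-6-(benzyloxy)-7-methoxy-3,9a-dimethyl-2,3,3a,9a-tetrahydro-4H-furo[2,3-b]chromen-5-yl]non-7-en-2-ol | COc1cc2c(c(C/C=C/CCCC[C@@H](C)O)c1OCc1ccccc1)C[C@H]1[C@H](C)CO[C@@]1(C)O2 | intermediate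
21 | (3S,3aS,9aS)-5-[(8R)-8-hydroxynonyl]-7-methoxy-3,9a-dimethyl-2,3,3a,9a-tetrahydro-4H-furo[2,3-b]chromen-6-ol | COc1cc2c(c(CCCCCCC[C@@H](C)O)c1O)C[C@H]1[C@H](C)CO[C@@]1(C)O2 | intermediate
22 | (3S,3aS,9aS)-5-[(8R)-8-hydroxynonyl]-7-methoxy-3,9a-dimethyl-2,3,3a,9a-tetrahydro-4H-furo[2,3-b]chromen-6-yl trifluoromethanesulfonate | COc1cc2c(c(CCCCCCC[C@@H](C)O)c1OS(=O)(=O)C(F)(F)F)C[C@H]1[C@H](C)CO[C@@]1(C)O2 | intermediate
23 | lasiodiplactone A | COc1cc2c(c3c1C(=O)O[C@H](C)CCCCCCC3)C[C@H]1[C@H](C)CO[C@@]1(C)O2 | target

Total step count: 16. Longest linear sequence: 15 steps (steps 1 to 11 and 13 to 16, from compound 1); step 12 is a one-step side branch.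

Steps most likely to fail

Step 11. The oxocarbenium ion may lose the C3a proton and scramble that centre, the silyl group may transfer too slowly for ring C to close, or the hydroperoxide may fall back to the benzylic cation by loss of hydrogen peroxide. The fallback builds rings B and C by a hetero-Diels–Alder reaction of an ortho-quinone methide; it sets out from 5 (with lactone 7) and comes back at 15, bypassing steps 6 to 11. The lithium alkoxide of 5 undergoes bromine–lithium exchange (n-BuLi, 2.2 equiv, THF, −78 °C), and borylation with B(OMe)3 followed by NaOH/H2O2 oxidation should give the salicyl alcohol 3-allyl-4-(benzyloxy)-2-(hydroxymethyl)-5-methoxyphenol F1. Lactone 7 takes up one equivalent of MeLi at −78 °C to give the lactol (4S)-2,4-dimethyltetrahydrofuran-2-ol F2, which on acid-catalysed dehydration with distillation should give the enol ether (3S)-3,5-dimethyl-2,3-dihydrofuran F3. Heating F1 with excess F3 (toluene, 160 °C, sealed tube) should dehydrate F1 to the ortho-quinone methide, which adds across the enol ether in a [4+2] sense, anti to the C3 methyl group and with the oxygen-bearing alkene carbon bonding to the phenol oxygen, to give the cis-fused ketal 15.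

Step 16. Oxidative addition at the doubly ortho-substituted triflate and ring-closing alcoholysis of the hindered aroyl-palladium species may be slow, so that reduction of the triflate or chain growth between molecules takes over. The fallback separates carbonylation from ring closure; it sets out from 22 and comes back at 23. Hydroxycarbonylation of 22 (Pd(OAc)2, dppp, CO, KOAc, DMSO, 70 °C, aqueous work-up) should give the seco acid (3S,3aS,9aS)-5-[(8R)-8-hydroxynonyl]-7-methoxy-3,9a-dimethyl-2,3,3a,9a-tetrahydro-4H-furo[2,3-b]chromene-6-carboxylic acid F4. Treatment with 2,2'-dipyridyl disulfide and PPh3 should give its S-(pyridin-2-yl) thioester F5, and AgOTf in toluene at high dilution (silver-assisted Corey–Nicolaou lactonisation) should close ring D by acyl transfer, again without inverting the carbinol, to give 23.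

Step 7. t-BuLi may attack or deprotonate the lactone before the exchange is complete, and the keto alcohol may lose its C2 configuration by enolisation or by dehydration of its hemiketal during handling. The fallback uses a Weinreb amide as the acyl partner and a protected hydroxyl; it sets out from 9 and comes back at 13, bypassing 11 and 12. Opening of 9 with Me(MeO)NH·HCl and AlMe3 (CH2Cl2, 0 °C) should give the hydroxy amide (2S,3S)-2-{[2-allyl-3-(benzyloxy)-6-bromo-4-methoxyphenyl]methyl}-4-hydroxy-N-methoxy-N,3-dimethylbutanamide F6, which is silylated at once (TBSCl, imidazole) to its tert-butyldimethylsilyl ether F7. Bromine–lithium exchange (t-BuLi, THF, −78 °C) and Parham cyclisation onto the amide should give (2S)-4-allyl-5-(benzyloxy)-2-[(2S)-1-(tert-butyldimethylsilyloxy)propan-2-yl]-6-methoxy-2,3-dihydro-1H-inden-1-one F8, whose stable chelate releases the ketone only on quench. MeMgBr with CeCl3 then gives 13.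

Further compounds
F1 | step 11 | 3-allyl-4-(benzyloxy)-2-(hydroxymethyl)-5-methoxyphenol | COc1cc(O)c(CO)c(CC=C)c1OCc1ccccc1
F2 | step 11 | (4S)-2,4-dimethyltetrahydrofuran-2-ol | CC1(O)C[C@H](C)CO1
F3 | step 11 | (3S)-3,5-dimethyl-2,3-dihydrofuran | CC1=C[C@H](C)CO1
F4 | step 16 | (3S,3aS,9aS)-5-[(8R)-8-hydroxynonyl]-7-methoxy-3,9a-dimethyl-2,3,3a,9a-tetrahydro-4H-furo[2,3-b]chromene-6-carboxylic acid | COc1cc2c(c(CCCCCCC[C@@H](C)O)c1C(=O)O)C[C@H]1[C@H](C)CO[C@@]1(C)O2
F5 | step 16 | S-(pyridin-2-yl) thioester of F4 | COc1cc2c(c(CCCCCCC[C@@H](C)O)c1C(=O)Sc1ccccn1)C[C@H]1[C@H](C)CO[C@@]1(C)O2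
F6 | step 7 | (2S,3S)-2-{[2-allyl-3-(benzyloxy)-6-bromo-4-methoxyphenyl]methyl}-4-hydroxy-N-methoxy-N,3-dimethylbutanamide | COc1cc(Br)c(C[C@@H]([C@H](C)CO)C(=O)N(C)OC)c(CC=C)c1OCc1ccccc1
F7 | step 7 | tert-butyldimethylsilyl ether of F6 | COc1cc(Br)c(C[C@@H]([C@H](C)CO[Si](C)(C)C(C)(C)C)C(=O)N(C)OC)c(CC=C)c1OCc1ccccc1
F8 | step 7 | (2S)-4-allyl-5-(benzyloxy)-2-[(2S)-1-(tert-butyldimethylsilyloxy)propan-2-yl]-6-methoxy-2,3-dihydro-1H-inden-1-one | COc1cc2c(c(CC=C)c1OCc1ccccc1)C[C@@H]([C@H](C)CO[Si](C)(C)C(C)(C)C)C2=O
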